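Readings and results stem from a simulated flask for substances that don't exist; noise was put on by code.

Saturday's flask is slow: after 90.0 s it reads 11.3% open intermediate and 0.2% target, so I ask how far the longer time of the new flasks makes up for that slowness.

| flask | substrate | gas | temperature | remark | time |
|---|---|---|---|---|---|
| Saturday's | 0.45 M | 80 mM (held) | 60 °C | run made earlier |  |
| north | 0.30 M | 80 mM (held) | 60 °C |  | 15 min |
| east | 0.30 M | 80 mM (held) | 90 °C |  | 15 min |
| south-east | 0.30 M | 80 mM (held) | 30 °C |  | 15 min |
| south-west | 0.30 M | 80 mM (held) | 120 °C |  | 15 min |

Saturday's run (percent of the substrate charged)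

| time / s | open intermediate / % | target / % |
|---|---|---|
| 10.0 | 0.8 | 0 |
| 15.0 | 3.1 | 0 |
| 40.0 | 6.9 | 0.3 |
| 90.0 | 11.3 | 0.2 |

(each reading ± 1 percentage point)

- at the start none of the gas is in solution
- the earlier runs do not show what temperature does; that part of a forecast is a guess

* the best flask by amount of open intermediate, in percent of the substrate charged; "all alike" if 1.5 percentage points covers them all (north / east / south-east / south-west / all alike)
* amount of open intermediate at the end, in percent of the substrate charged, north
* amount of open intermediate at the end, in percent of the substrate charged, east
* amount of open intermediate at the end, in percent of the substrate charged, south-east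
* amount of open intermediate at the end, in percent of the substrate charged, south-west

I take the opening as first order, with rate k[substrate], so the share opened does not depend on the charge and Saturday's 0.45 M carries over to north's 0.30 M. The last reading, with its scatter, then gives k = 0.07994 min⁻¹. For north the opening number is 1.20; it is the time the flask gets divided by the mean time a substrate waits to open, a Damköhler number. With no way back and no onward loss, the share opened is one minus the exponential of minus that number, so on those terms I reckon 69.9% for north.

Is one number enough? At 40.0 s it gives 5.19% against a reading of 6.9%, a gap of 1.7 percentage points where one reading scatters by 1 point, so the readings demand no second number yet. But they reach an opening number of just 0.120, and north runs ten times as long, so a ceiling or a drain further on stays unseen. Temperature lies outside the number too: for the other flasks I have no figure, and naming north as best is a guess.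

The forecast gives north 25%, east 10%, south-east 18% and south-west 4%, with north best, and says of the hot flasks “onward loss to target and an unfavourable equilibrium should leave little”. My north stands higher.

The flasks give north 67.7%, east 61.5%, south-east 2.91% and south-west 17.6%, with north best.

    substrate ⇌ open intermediate (K = 1.90, k = 0.0300 s⁻¹, Ea = 104 kJ mol⁻¹, ΔH = −67.0 kJ mol⁻¹)
    target ⇌ isomer of the product (K = 31.0, k = 0.00150 s⁻¹, Ea = 105 kJ mol⁻¹, ΔH = −41.0 kJ mol⁻¹)
    partner → second intermediate (k = 5.10 × 10⁻⁴ s⁻¹, Ea = 122 kJ mol⁻¹)
    gas ⇌ partner, rate k4*(csat - [partner]) (kL = 0.00240 s⁻¹)
    open intermediate + second intermediate → target (k = 0.00810 L mol⁻¹ s⁻¹, Ea = 75.0 kJ mol⁻¹)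
    2 open intermediate → homo product (k = 1.70 × 10⁻⁴ L mol⁻¹ s⁻¹, Ea = 79.0 kJ mol⁻¹)
    (constants at 90 °C)

North lies 2.2 points under my 69.9%. The neighbour is north read at 4.0 min, a quarter of the time. Its opening number is 0.320, and that gives 27.4% open intermediate. The neighbour holds 27.4% open intermediate, with 72.6% of the charge still substrate.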